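The route rests on unveiling, not cyclising, the ten-membered ring: because the C6 oxygen is 1,3 to C1 through C10, a C6–C10 bond turns the germacrane ring into a cis-fused bicycle of a cyclopentane (C6–C7–C8–C9–C10) and a cycloheptene (C10–C1–C2–C3–C4–C5–C6). Grob fragmentation of its C6 alkoxide/C1 mesylate cleaves C6–C10 and delivers in one operation the C6 ketone, the (E)-C1=C10 olefin and the ring-inherited (Z)-C4=C5 enone. The precursor 22 carries the equatorial C1 mesylate cis to the C10 methyl and C6 hydroxyl, the C2 silyl ether, and PMB-protected C8–O and C12–O; it is built by chelation-controlled Mukaiyama aldol, vinyl addition and metathesis.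

Key step: step 17

Remark: germacrane numbering of the target (C1–C15) is used for every intermediate; α/β refer to the flat drawing in which the C7 side chain is β; PMB = 4-methoxybenzyl, TBS = tert-butyldimethylsilyl, TES = triethylsilyl; metal alkoxides and enolates of numbered compounds are not numbered separately.
Assumption: hydride reduction of the C6 ketone of 23 follows the Felkin–Anh sense set by C7 and gives the 6β alcohol; the endgame uses this alcohol to direct the epoxidation and then inverts C6.

Step 1
Reactants: 1 (1R,5S)-2-oxabicyclo[3.3.0]oct-6-en-3-one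
Product: 2 (1R,2S)-2-(2-hydroxyethyl)cyclopent-3-en-1-ol
Conditions: LiAlH4, THF, 0 °C to rt
Reagents that add atoms: none
Why: Hydride reduction of the γ-lactone to the 1,4-diol should leave both stereocentres untouched and expose C8–OH and the C11–C12 arm on C7.

Step 2
Reactants: 2 (1R,2S)-2-(2-hydroxyethyl)cyclopent-3-en-1-ol
Product: 3 bis-PMB ether of 2 (C8 OPMB cis to the C7 CH2CH2OPMB arm; C6=C10 olefin)
Conditions: NaH, PMBCl, n-Bu4NI (cat.), DMF, 0 °C to rt
Reagents that add atoms: 4-methoxybenzyl chloride, COc1ccc(CCl)cc1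
Why: Williamson etherification of both alkoxides installs ethers that should survive every later base, hydride, Lewis acid and metathesis step and fall together to DDQ.

Step 3
Reactants: 3 bis-PMB ether
Product: 4 C6–C10 epoxide (oxirane trans to the C7 arm and the C8 ether)
Conditions: mCPBA, CH2Cl2, 0 °C
Reagents that add atoms: 3-chloroperbenzoic acid, O=C(OO)c1cccc(Cl)c1
Why: Prilezhaev epoxidation should occur on the face opposite the allylic C7 arm and the homoallylic C8 ether, and the two new centres are erased again in steps 4 and 5.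

Step 4
Reactants: 4 C6–C10 epoxide
Product: 7 allylic alcohol (C6–OH trans to the C7 arm; C9=C10), via hydroxy selenide 5 (not isolated), via selenoxide 6 (not isolated)
Conditions: (PhSe)2, NaBH4, EtOH, 78 °C; then H2O2, THF, 0 °C to rt
Reagents that add atoms: none
Why: Benzeneselenolate should open the epoxide anti at C10 (attack at C6 is blocked by the cis C7 arm on the approach face), and selenoxide syn-elimination, which avoids the carbinol carbon, moves the olefin to C9=C10.

Step 5
Reactants: 7 allylic alcohol
Product: 8 (4R,5R)-4-(PMB-oxy)-5-[2-(PMB-oxy)ethyl]cyclopent-2-en-1-one (C6 ketone)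
Conditions: Dess–Martin periodinane, pyridine, CH2Cl2, rt
Reagents that add atoms: none
Why: Dess–Martin oxidation of the allylic alcohol gives the enone under non-basic conditions, so C7 (α to the carbonyl) and the C8 ether (β to it) are not put at risk.

Step 6
Reactants: 8 enone
Product: 9 2-iodo enone (iodine on C10)
Conditions: I2, pyridine, CH2Cl2, rt
Reagents that add atoms: iodine, II
Why: α-Iodination of the enone by conjugate addition of pyridine, iodination of the enolate and elimination (addition–elimination of the Baylis–Hillman type) functionalises C10 only.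

Step 7
Reactants: 9 2-iodo enone
Product: 10 2-methyl enone (C14 on C10)
Conditions: Me4Sn, Pd2(dba)3 (cat.), AsPh3, CuI (cat.), NMP, 80 °C
Reagents that add atoms: tetramethylstannane, C[Sn](C)(C)C
Why: Stille coupling of the 2-iodoenone installs the C14 methyl under neutral conditions.

Step 8
Reactants: 10 2-methyl enone
Product: 11 triethylsilyl enol ether (C6–OSiEt3, C6=C10)
Conditions: Et3SiH, RhCl(PPh3)3 (cat.), benzene, 60 °C
Reagents that add atoms: triethylsilane, CC[SiH](CC)CC
Why: Rhodium-catalysed 1,4-hydrosilylation puts hydride on C9 and silicon on oxygen, giving the C6=C10 enol silane as one regioisomer, which deprotonation of the saturated ketone could not guarantee (C7–H competes and a C7 enolate would expel the C8 ether).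

Step 9
Reactants: 12 (R)-glycidol; 13 isopropenylmagnesium bromide
Product: 14 (S)-4-methylpent-4-ene-1,2-diol
Conditions: CuI (cat.), THF, −30 to 0 °C
Reagents that add atoms: none
Why: Copper-catalysed Grignard opening of the epoxide at its CH2 terminus (the first equivalent is spent on the hydroxyl) leaves the glycidol stereocentre, the future C2, untouched.

Step 10
Reactants: 14 (S)-4-methylpent-4-ene-1,2-diol
Product: 15 (S)-1,2-bis(TBS-oxy)-4-methylpent-4-ene
Conditions: TBSCl, imidazole, DMF, rt
Reagents that add atoms: tert-butyldimethylsilyl chloride, CC(C)(C)[Si](C)(C)Cl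
Why: Exhaustive silylation is simpler than differentiating the diol directly and places on C2–O the group that is kept until the last steps.

Step 11
Reactants: 15 bis-TBS ether
Product: 16 (S)-2-(TBS-oxy)-4-methylpent-4-en-1-ol
Conditions: HF·pyridine, pyridine, THF, 0 °C
Reagents that add atoms: none
Why: The primary silyl ether is cleaved faster than the secondary one on steric grounds, freeing only the future C1 hydroxyl.

Step 12
Reactants: 16 primary alcohol
Product: 17 (S)-2-(TBS-oxy)-4-methylpent-4-enal
Conditions: Dess–Martin periodinane, pyridine, CH2Cl2, 0 °C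
Reagents that add atoms: none
Why: Dess–Martin oxidation should give the α-silyloxy aldehyde without epimerising C2, provided it is used at once.

Step 13
Reactants: 11 triethylsilyl enol ether; 17 α-silyloxy aldehyde
Product: 18 aldol adduct (C6 ketone; C10 methyl cis to the C7 arm and C8 ether; C1–OH and C2–OTBS syn)
Conditions: Me2AlCl (2.5 equiv), CH2Cl2, −78 °C
Reagents that add atoms: none
Why: Mukaiyama aldol under chelation control: Me2AlCl bridges the aldehyde and α-silyloxy oxygens, so the enol silane should attack C1 anti to the methallyl group (anti-Felkin, C1–O/C2–O syn) through its face opposite the C7 arm and C8 ether, creating the C10 quaternary centre and C1 with C1–O syn to C9 (zigzag C6–C10–C1–C2), the relation the fragmentation needs, whereas a chair lithium aldol would give the C1 epimer and hence the (Z)-olefin.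

Step 14
Reactants: 18 aldol adduct; 19 vinylmagnesium bromide
Product: 20 vinyl carbinol (C6–OH cis to the C10 methyl; vinyl cis to the C1 chain)
Conditions: CeCl3, THF, −78 °C
Reagents that add atoms: none
Why: Organocerium 1,2-addition to the hindered, enolisable ketone: the C10 methyl, the C7 arm and the C8 ether shield the upper face and the C1 alkoxide chelates the carbonyl, so vinyl should enter from the lower face, cis to the C1 chain, setting C6 for a cis ring fusion, while low basicity suppresses retro-aldol and C7 enolisation.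

Step 15
Reactants: 20 vinyl carbinol
Product: 21 cis-fused bicyclo[5.3.0]dec-4-ene-1,6-diol (C1–OH, C6–OH, C10 methyl, C7 arm and C8 OPMB on one face, C2 OTBS on the other)
Conditions: second-generation Grubbs catalyst RuCl2(=CHPh)(PCy3)(H2IMes) (cat.), CH2Cl2, 40 °C
Reagents that add atoms: none
Why: Ring-closing metathesis between the vinyl and isopropenyl groups, held cis on adjacent carbons, closes the cycloheptene with loss of ethene; the trisubstituted C4=C5 olefin is Z by ring constraint and no stereocentre changes.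

Step 16
Reactants: 21 bicyclic diol
Product: 22 bicyclic C6 alcohol C1 mesylate
Conditions: MsCl, Et3N, CH2Cl2, −20 °C
Reagents that add atoms: methanesulfonyl chloride, CS(=O)(=O)Cl
Why: Sulfonylation through sulfene selects the secondary C1–OH over the tertiary allylic C6–OH, and the amine base does not form the C6 alkoxide, so the 1,3-hydroxy mesylate should be isolable without premature fragmentation.

Step 17
Reactants: 22 bicyclic C6 alcohol C1 mesylate
Product: 23 (1(10)E,4Z)-2α-(TBS-oxy)-8β-(PMB-oxy)-7β-[2-(PMB-oxy)ethyl]-4,10-dimethylcyclodeca-1(10),4-dien-6-one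
Conditions: KOt-Bu (1.05 equiv), THF, 0 °C; pH 7 buffer
Reagents that add atoms: none
Why: Deprotonation of the tertiary C6–OH gives an alkoxide whose lone pair pushes into the C6–C10 σ bond while the antiperiplanar C1–OMs bond ionises, so C6=O and C1=C10 form and the shared bond breaks in one concerted, cation-free event; the closest known reaction type is the Grob (Wharton) fragmentation of cyclic 1,3-diol monosulfonates to medium-ring cycloalkenones. The ten-membered ring is not closed by an exo or endo attack but arises by merging the five- and seven-membered rings through cleavage of their common bond. No stereocentre is created; the new stereoelement, the (E)-C1=C10 olefin, follows stereospecifically from the C1/C10 relative configuration set in step 13, because in the chair-like cycloheptene conformer with equatorial mesylate (anti to C6–C10) C2 lies anti to C9, and the (Z)-C4=C5 olefin is carried over from the seven-membered ring. The selectivity needed is fragmentation over substitution and elimination: the cis-1,3 relation of C6–O and C1–OMs forbids backside oxetane closure, the equatorial mesylate has no antiperiplanar hydrogen, and the cis ring fusion lets C9 sit equatorial. One equivalent of base, low temperature and a buffered quench should keep the product, a β-alkoxy ketone, from losing the C8 ether or epimerising at C7.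

Step 18
Reactants: 23 cyclodecadienone
Product: 24 6β allylic alcohol (C6 epimeric to the target)
Conditions: NaBH4, CeCl3·7H2O, MeOH, −78 °C
Reagents that add atoms: none
Why: Luche 1,2-reduction of the enone: hydride should add to C6 in the Felkin–Anh sense set by C7 (C8 branch anti to the nucleophile), giving the 6β carbinol, which is the epimer able to direct the epoxidation to the required face.

Step 19
Reactants: 24 6β allylic alcohol
Product: 25 4α,5α-epoxy-6β-ol (threo epoxy alcohol)
Conditions: t-BuOOH, VO(acac)2 (cat.), CH2Cl2, 0 °C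
Reagents that add atoms: tert-butyl hydroperoxide, CC(C)(C)OO
Why: Vanadium alkoxide-directed epoxidation is chemoselective for C4=C5 (the C1=C10 olefin has only a silylated allylic oxygen); with C3 cis to C6, 1,3-allylic strain holds H6 in the olefin plane and oxygen is delivered to the face of the C6 oxygen (threo), which for the 6β alcohol is the 4R,5S epoxide of the target, cis because the olefin is Z.

Step 20
Reactants: 25 threo epoxy alcohol
Product: 26 4α,5α-epoxy-6-ketone
Conditions: Dess–Martin periodinane, pyridine, CH2Cl2, 0 °C to rt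
Reagents that add atoms: none
Why: Dess–Martin oxidation returns the C6 ketone under buffered conditions that spare the epoxide, the β-situated C8 ether and C7, and erases the C6 configuration once it has directed the epoxidation.

Step 21
Reactants: 26 epoxy ketone
Product: 27 4α,5α-epoxy-6α-ol (erythro epoxy alcohol, 6S)
Conditions: Zn(BH4)2, Et2O, −20 °C
Reagents that add atoms: none
Why: Chelation-controlled reduction of the α,β-epoxy ketone: zinc bridges the carbonyl and epoxide oxygens and hydride attacks anti to the oxirane C4, which should give the erythro (anti) epoxy alcohol, the C6 configuration of the target.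

Step 22
Reactants: 27 erythro epoxy alcohol
Product: 28 C6 TES ether
Conditions: TESOTf, 2,6-lutidine, CH2Cl2, −78 °C
Reagents that add atoms: triethylsilyl trifluoromethanesulfonate, CC[Si](CC)(CC)OS(=O)(=O)C(F)(F)F
Why: Silylation with the silyl triflate and a hindered base masks the hindered C6–OH at low temperature without opening the epoxide, so that only C8–OH can lactonise onto C12 and no ester is present in the enolate step.

Step 23
Reactants: 28 C6 TES ether
Product: 29 C8,C12 diol
Conditions: DDQ, CH2Cl2/pH 7 buffer, 0 °C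
Reagents that add atoms: none
Why: Oxidative cleavage of both PMB ethers through their benzylic oxocarbenium ions in a buffered two-phase medium should spare the silyl ethers, the epoxide and both trisubstituted olefins.

Step 24
Reactants: 29 C8,C12 diol
Product: 31 cis-fused 8,12-lactone, via lactol 30 (not isolated)
Conditions: TEMPO (cat.), PhI(OAc)2, CH2Cl2, rt
Reagents that add atoms: none
Why: Oxoammonium (TEMPO) oxidation selects the primary C12–OH; the aldehyde closes onto C8–OH and the lactol is oxidised on to the γ-lactone, the silylated C6 oxygen being unable to compete.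

Step 25
Reactants: 31 lactone
Product: 32 C11 dimethylaminomethyl lactone (Mannich base)
Conditions: LDA, THF, −78 °C; then CH2=NMe2+ I−, −78 °C to rt
Reagents that add atoms: N,N-dimethylmethyleneiminium iodide (Eschenmoser's salt), C=[N+](C)C.[I-]
Why: Mannich reaction of the lactone lithium enolate aminomethylates C11 (presumably trans to C6), a centre that is removed in step 26.

Step 26
Reactants: 32 Mannich base
Product: 34 α-methylene lactone bis-silyl ether, via ammonium iodide 33 (not isolated)
Conditions: MeI, MeOH, rt; then NaHCO3, CH2Cl2/H2O, rt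
Reagents that add atoms: none
Why: Quaternisation and base-induced β-elimination of trimethylamine (Hofmann-type, E1cB) unveil the exocyclic C11=C13 methylene.

Step 27
Reactants: 34 α-methylene lactone bis-silyl ether
Product: 35 2α,6α-diol
Conditions: HF·pyridine, pyridine, THF, 0 °C to rt
Reagents that add atoms: none
Why: Fluoride cleaves both silyl ethers in a pyridine-buffered, non-basic medium, which avoids alkoxide-driven translactonisation to C6 and conjugate addition to the methylene lactone and is too weakly acidic to open the epoxide.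

Step 28
Reactants: 35 2α,6α-diol
Product: 36 target, (1(10)E,2S,4R,5S,6S,7R,8R)-2,6-diacetoxy-4,5-epoxygermacra-1(10),11(13)-dien-12,8-olide
Conditions: Ac2O, pyridine, DMAP (cat.), CH2Cl2, 0 °C
Reagents that add atoms: acetic anhydride, CC(=O)OC(C)=O
Why: DMAP-catalysed acylation of the two secondary alcohols gives the 2,6-diacetate without touching the epoxide or the methylene lactone.

Compound list
1 | (1R,5S)-2-oxabicyclo[3.3.0]oct-6-en-3-one | C1C(=O)O[C@@H]2CC=C[C@H]12 | starting material
2 | (1R,2S)-2-(2-hydroxyethyl)cyclopent-3-en-1-ol | OCC[C@H]1C=CC[C@H]1O | intermediate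
3 | cis-4-(4-methoxybenzyloxy)-3-[2-(4-methoxybenzyloxy)ethyl]cyclopentene (bis-PMB ether of 2) | COc1ccc(COCC[C@H]2C=CC[C@H]2OCc2ccc(OC)cc2)cc1 | intermediate
4 | C6–C10 epoxide of 3, oxirane trans to the C7 arm and C8 ether | COc1ccc(COCC[C@H]2[C@@H]3O[C@@H]3C[C@H]2OCc2ccc(OC)cc2)cc1 | intermediate
5 | trans hydroxy selenide (C6–OH, C10–SePh) | COc1ccc(COCC[C@H]2[C@H](O)[C@@H]([Se]c3ccccc3)C[C@H]2OCc2ccc(OC)cc2)cc1 | intermediate
6 | selenoxide of 5 | COc1ccc(COCC[C@H]2[C@H](O)[C@@H]([Se](=O)c3ccccc3)C[C@H]2OCc2ccc(OC)cc2)cc1 | intermediate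
7 | 4-(PMB-oxy)-5-[2-(PMB-oxy)ethyl]cyclopent-2-en-1-ol, OH trans to the arm | COc1ccc(COCC[C@H]2[C@H](O)C=C[C@H]2OCc2ccc(OC)cc2)cc1 | intermediate
8 | (4R,5R)-4-(4-methoxybenzyloxy)-5-[2-(4-methoxybenzyloxy)ethyl]cyclopent-2-en-1-one | COc1ccc(COCC[C@H]2C(=O)C=C[C@H]2OCc2ccc(OC)cc2)cc1 | intermediate
9 | 2-iodo derivative of 8 | COc1ccc(COCC[C@H]2C(=O)C(I)=C[C@H]2OCc2ccc(OC)cc2)cc1 | intermediate
10 | 2-methyl derivative of 8 | COc1ccc(COCC[C@H]2C(=O)C(C)=C[C@H]2OCc2ccc(OC)cc2)cc1 | intermediate
11 | 2-methyl-1-(triethylsilyloxy)cyclopentene with cis 4-OPMB and 5-[2-(PMB-oxy)ethyl] (C6=C10 enol silane) | COc1ccc(COCC[C@H]2C(O[Si](CC)(CC)CC)=C(C)C[C@H]2OCc2ccc(OC)cc2)cc1 | intermediate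
12 | (R)-glycidol | C1O[C@@H]1CO | starting material
13 | isopropenylmagnesium bromide | C=C(C)[Mg]Br | starting material
14 | (S)-4-methylpent-4-ene-1,2-diol | OC[C@@H](O)CC(C)=C | intermediate
15 | (S)-1,2-bis(tert-butyldimethylsilyloxy)-4-methylpent-4-ene | CC(C)(C)[Si](C)(C)OC[C@@H](O[Si](C)(C)C(C)(C)C)CC(C)=C | intermediate
16 | (S)-2-(tert-butyldimethylsilyloxy)-4-methylpent-4-en-1-ol | OC[C@@H](O[Si](C)(C)C(C)(C)C)CC(C)=C | intermediate
17 | (S)-2-(tert-butyldimethylsilyloxy)-4-methylpent-4-enal | O=C[C@@H](O[Si](C)(C)C(C)(C)C)CC(C)=C | intermediate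
18 | aldol adduct: 2-methylcyclopentanone with the C1(OH)–C2(OTBS)–methallyl chain on C10, trans to the C7 arm and C8 OPMB; C1–OH/C2–OTBS syn | COc1ccc(COCC[C@H]2C(=O)[C@](C)([C@H](O)[C@@H](O[Si](C)(C)C(C)(C)C)CC(C)=C)C[C@H]2OCc2ccc(OC)cc2)cc1 | intermediate
19 | vinylmagnesium bromide | C=C[Mg]Br | starting material
20 | vinyl carbinol: C6 tertiary alcohol, vinyl cis to the C1 chain, OH cis to the C10 methyl | COc1ccc(COCC[C@H]2[C@](O)(C=C)[C@](C)([C@H](O)[C@@H](O[Si](C)(C)C(C)(C)C)CC(C)=C)C[C@H]2OCc2ccc(OC)cc2)cc1 | intermediate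
21 | cis-fused 4,10-dimethylbicyclo[5.3.0]dec-4-ene-1,6-diol with 2-OTBS, 8-OPMB and 7-[2-(PMB-oxy)ethyl] (target numbering) | C[C@]12[C@H](O)[C@@H](O[Si](C)(C)C(C)(C)C)CC(C)=C[C@@]1(O)[C@H](CCOCc3ccc(OC)cc3)[C@H](OCc3ccc(OC)cc3)C2 | intermediate
22 | C1 mesylate of 21 (key-step precursor) | C[C@]12[C@H](OS(C)(=O)=O)[C@@H](O[Si](C)(C)C(C)(C)C)CC(C)=C[C@@]1(O)[C@H](CCOCc3ccc(OC)cc3)[C@H](OCc3ccc(OC)cc3)C2 | intermediate
23 | (1(10)E,4Z)-cyclodeca-1(10),4-dien-6-one with 2α-OTBS, 8β-OPMB, 7β-[2-(PMB-oxy)ethyl] (key-step product) | COc1ccc(CO[C@@H]2C/C(C)=C/[C@@H](O[Si](C)(C)C(C)(C)C)C/C(C)=C\C(=O)[C@@H]2CCOCc3ccc(OC)cc3)cc1 | intermediate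
24 | 6β-hydroxy (1(10)E,4Z)-diene | COc1ccc(CO[C@@H]2C/C(C)=C/[C@@H](O[Si](C)(C)C(C)(C)C)C/C(C)=C\[C@H](O)[C@@H]2CCOCc3ccc(OC)cc3)cc1 | intermediate
25 | 4α,5α-epoxy-6β-ol | COc1ccc(CO[C@@H]2C/C(C)=C/[C@@H](O[Si](C)(C)C(C)(C)C)C[C@@]3(C)O[C@H]3[C@H](O)[C@@H]2CCOCc4ccc(OC)cc4)cc1 | intermediate
26 | 4α,5α-epoxy-6-ketone | COc1ccc(CO[C@@H]2C/C(C)=C/[C@@H](O[Si](C)(C)C(C)(C)C)C[C@@]3(C)O[C@H]3C(=O)[C@@H]2CCOCc4ccc(OC)cc4)cc1 | intermediate
27 | 4α,5α-epoxy-6α-ol | COc1ccc(CO[C@@H]2C/C(C)=C/[C@@H](O[Si](C)(C)C(C)(C)C)C[C@@]3(C)O[C@H]3[C@@H](O)[C@@H]2CCOCc4ccc(OC)cc4)cc1 | intermediate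
28 | C6 triethylsilyl ether of 27 | COc1ccc(CO[C@@H]2C/C(C)=C/[C@@H](O[Si](C)(C)C(C)(C)C)C[C@@]3(C)O[C@H]3[C@@H](O[Si](CC)(CC)CC)[C@@H]2CCOCc4ccc(OC)cc4)cc1 | intermediate
29 | C8,C12 diol (2-OTBS, 6-OTES, 4,5-epoxide) | O[C@@H]1C/C(C)=C/[C@@H](O[Si](C)(C)C(C)(C)C)C[C@@]2(C)O[C@H]2[C@@H](O[Si](CC)(CC)CC)[C@@H]1CCO | intermediate
30 | C12 lactol (8,12-hemiacetal, C12 epimers) | C1C(O)O[C@@H]2C/C(C)=C/[C@@H](O[Si](C)(C)C(C)(C)C)C[C@@]3(C)O[C@H]3[C@@H](O[Si](CC)(CC)CC)[C@H]12 | intermediate
31 | cis-fused 8,12-lactone (11,13-dihydro, 2-OTBS, 6-OTES) | C1C(=O)O[C@@H]2C/C(C)=C/[C@@H](O[Si](C)(C)C(C)(C)C)C[C@@]3(C)O[C@H]3[C@@H](O[Si](CC)(CC)CC)[C@H]12 | intermediate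
32 | C11 dimethylaminomethyl lactone | CN(C)C[C@H]1C(=O)O[C@@H]2C/C(C)=C/[C@@H](O[Si](C)(C)C(C)(C)C)C[C@@]3(C)O[C@H]3[C@@H](O[Si](CC)(CC)CC)[C@H]12 | intermediate
33 | C11 trimethylammoniomethyl lactone iodide | C[N+](C)(C)C[C@H]1C(=O)O[C@@H]2C/C(C)=C/[C@@H](O[Si](C)(C)C(C)(C)C)C[C@@]3(C)O[C@H]3[C@@H](O[Si](CC)(CC)CC)[C@H]12.[I-] | intermediate
34 | α-methylene lactone with 2-OTBS and 6-OTES | C=C1C(=O)O[C@@H]2C/C(C)=C/[C@@H](O[Si](C)(C)C(C)(C)C)C[C@@]3(C)O[C@H]3[C@@H](O[Si](CC)(CC)CC)[C@H]12 | intermediate
35 | 2α,6α-dihydroxy-4α,5α-epoxygermacra-1(10),11(13)-dien-12,8-olide | C=C1C(=O)O[C@@H]2C/C(C)=C/[C@@H](O)C[C@@]3(C)O[C@H]3[C@@H](O)[C@H]12 | intermediate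
36 | (1(10)E,2S,4R,5S,6S,7R,8R)-2,6-diacetoxy-4,5-epoxygermacra-1(10),11(13)-dien-12,8-olide (CNP0270851.1) | C=C1C(=O)O[C@@H]2C/C(C)=C/[C@@H](OC(C)=O)C[C@@]3(C)O[C@H]3[C@@H](OC(C)=O)[C@H]12 | target

Total step count: 28. Longest linear sequence: 24 steps (steps 1–8 and 13–28, from 1 to 36); the aldehyde branch (steps 9–12) adds 4.

Steps most likely to fail

Step 13. The process at risk is facial selection at the aldehyde: if chelation by the silyl ether is lost the C1 epimer forms, the Lewis acid may also trigger an ene reaction of the methallyl olefin, and the quaternary centre forms slowly. The fallback gives up setting C1 in the aldol and sets it by reduction in the bicycle. It sets out from 11: methyllithium cleaves the enol silane to the regiodefined lithium enolate F1, whose chair (Zimmerman–Traxler) aldol with 17 in the Felkin–Anh sense should give the C1-epimeric aldol F2, all control elements being matched. Cerium-mediated addition of 19 then gives the vinyl carbinol F3 and ring-closing metathesis the C1-epimeric bicyclic diol F4. Dess–Martin oxidation of its secondary carbinol gives the hydroxy ketone F5, and a Narasaka–Prasad reduction (Et2BOMe, NaBH4, THF/MeOH, −78 °C) through the boron chelate with the C6 hydroxyl should deliver the cis-1,3-diol, coming back to the route at 21.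

Step 21. The process at risk is erosion of facial selectivity, because the wanted epoxide chelation is opposed by the Felkin–Anh bias of C7 and by possible chelation to the C8 ether. The fallback inverts C6 by substitution instead of by oxidation and reduction. It sets out from 25: a Mitsunobu reaction with 4-nitrobenzoic acid (PPh3, DIAD, toluene) should give the inverted 6α 4-nitrobenzoate F6, and methanolysis (K2CO3, MeOH, 0 °C) comes back to the route at 27 without passing through 26.

Step 17. The process at risk is base-induced damage to the product (loss of the C8 ether by β-elimination, epimerisation at C7) or slow fragmentation of an aggregated potassium alkoxide. The fallback generates the alkoxide without free base. It sets out from 22: silylation of the tertiary hydroxyl (N-trimethylsilylimidazole) gives the C6 trimethylsilyl ether F7, and anhydrous fluoride (tris(dimethylamino)sulfonium difluorotrimethylsilicate, THF, −20 °C) unmasks a naked alkoxide that should fragment at once, coming back to the route at 23.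

Further compounds
F1 | step 13 | lithium enolate of the 2-methylcyclopentanone (O–C6=C10) | [Li+].[O-]C1=C(C)C[C@@H](OCc2ccc(OC)cc2)[C@H]1CCOCc1ccc(OC)cc1
F2 | step 13 | C1-epimeric aldol adduct (C1–OH/C2–OTBS anti) | COc1ccc(COCC[C@H]2C(=O)[C@](C)([C@@H](O)[C@@H](O[Si](C)(C)C(C)(C)C)CC(C)=C)C[C@H]2OCc2ccc(OC)cc2)cc1
F3 | step 13 | C1-epimeric vinyl carbinol | COc1ccc(COCC[C@H]2[C@](O)(C=C)[C@](C)([C@@H](O)[C@@H](O[Si](C)(C)C(C)(C)C)CC(C)=C)C[C@H]2OCc2ccc(OC)cc2)cc1
F4 | step 13 | C1-epimeric bicyclic diol | C[C@]12[C@@H](O)[C@@H](O[Si](C)(C)C(C)(C)C)CC(C)=C[C@@]1(O)[C@H](CCOCc3ccc(OC)cc3)[C@H](OCc3ccc(OC)cc3)C2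
F5 | step 13 | bicyclic C6-hydroxy C1-ketone | C[C@]12C(=O)[C@@H](O[Si](C)(C)C(C)(C)C)CC(C)=C[C@@]1(O)[C@H](CCOCc3ccc(OC)cc3)[C@H](OCc3ccc(OC)cc3)C2
F6 | step 21 | 4α,5α-epoxy-6α-yl 4-nitrobenzoate | COc1ccc(CO[C@@H]2C/C(C)=C/[C@@H](O[Si](C)(C)C(C)(C)C)C[C@@]3(C)O[C@H]3[C@@H](OC(=O)c3ccc(cc3)[N+](=O)[O-])[C@@H]2CCOCc4ccc(OC)cc4)cc1
F7 | step 17 | C6 trimethylsilyl ether of 22 | C[C@]12[C@H](OS(C)(=O)=O)[C@@H](O[Si](C)(C)C(C)(C)C)CC(C)=C[C@@]1(O[Si](C)(C)C)[C@H](CCOCc3ccc(OC)cc3)[C@H](OCc3ccc(OC)cc3)C2
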